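**Strategy.** Each N-acyl-5,6-dihydropyridin-2(1H)-one ring is read as acetylene stitched between the lactam carbonyl carbon C2 and the ring methylene C5; the feature exploited is the cis CH=CH unit C3=C4 of the six-membered lactam. In one operation a 2-(disilylamino)ethyl cuprate adds syn across acetylene (C4–C5 bond) and the resulting (Z)-alkenylcuprate is acylated by methyl chloroformate (C2–C3 bond); unmasking the amine in the work-up closes the lactam. The precursor is a disilazane-protected 2-bromoethylamine. The centrosymmetric cyclobutane comes from head-to-tail [2+2] photodimerisation of two molecules of crystalline (E)-3,4-dimethoxycinnamic acid, and N-acylation of two equivalents of the lactam by the derived diacid chloride ends the route.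

Key step: step 2

Remark on the chemistry: lactam atoms are numbered N1, C2 (carbonyl), C3, C4, C5, C6; the target is the centrosymmetric, achiral α-truxillic-type diastereomer, so only relative configuration has to be controlled; crystalline 11 is assumed to adopt its head-to-tail photoreactive packing.

Step 1
Reactants: 1 2-bromoethylamine hydrobromide
Product: 2 1-(2-bromoethyl)-2,2,5,5-tetramethyl-1-aza-2,5-disilacyclopentane
Conditions: ClMe2SiCH2CH2SiMe2Cl, Et3N, CH2Cl2, 0 → 23 °C
Reagents that add atoms: 1,2-bis(chlorodimethylsilyl)ethane, C[Si](C)(Cl)CC[Si](C)(C)Cl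
Why: Twofold N-silylation of the primary amine (cyclic disilazane protection) should remove both N–H protons and turn nitrogen into a poor leaving group for the organometallic step.

Step 2
Reactants: 2 1-(2-bromoethyl)-2,2,5,5-tetramethyl-1-aza-2,5-disilacyclopentane; 3 acetylene; 4 methyl chloroformate
Product: 10 5,6-dihydropyridin-2(1H)-one, via alkyllithium 5 (not isolated), via lithium dialkylcuprate 6 (not isolated), via (Z)-dialkenylcuprate 7 (not isolated), via silyl-protected (Z)-ester 8 (not isolated), via (Z)-amino ester 9 (not isolated)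
Conditions: t-BuLi (2 equiv), Et2O–pentane, −78 °C; CuBr·SMe2 (0.5 equiv), −45 °C; HC≡CH (1 equiv per C–Cu bond), −50 → −25 °C; ClCO2Me, −40 → 0 °C; then 1 M HCl, 0 °C; then K2CO3, H2O–MeOH, 23 °C
Reagents that add atoms: none
Why: Bromine–lithium exchange and transmetalation to copper give a lithium dialkylcuprate whose alkyl groups add syn across acetylene, forming the C4–C5 bond and a (Z)-alkenylcuprate; acylation of the copper-bound carbon by methyl chloroformate proceeds with retention and forms the C2–C3 bond. The known reaction type is the syn-carbocupration of acetylene by lithium dialkylcuprates followed by trapping of the (Z)-dialkenylcuprate by a carbon electrophile. Aqueous acid then cleaves the disilazane, and on basification the free amine should close the ring by 6-exo-trig attack on the ester carbonyl (lactamisation), which only the Z isomer can undergo. No stereocentre is formed; the Z geometry comes from delivery of carbon and copper to the same side of the alkyne. The step needs single insertion of acetylene and survival of the β-amino organometallic, which the low temperature, the measured dose of acetylene and the poor leaving-group ability of the disilylamide should secure.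

Step 3
Reactants: 11 (E)-3,4-dimethoxycinnamic acid (two molecules per molecule of product)
Product: 12 (1α,2α,3β,4β)-2,4-bis(3,4-dimethoxyphenyl)cyclobutane-1,3-dicarboxylic acid
Conditions: hν (medium-pressure Hg lamp, Pyrex filter), powdered crystals of 11 suspended in H2O, 23 °C
Reagents that add atoms: (E)-3,4-dimethoxycinnamic acid (second molecule of 11), COc1ccc(/C=C/C(=O)O)cc1OC
Why: Topochemical [2+2] photocycloaddition of two E-alkenes stacked head-to-tail across an inversion centre should fix the regiochemistry and all four stereocentres, each aryl being trans to the carboxyl of its own monomer and cis to that of its partner.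

Step 4
Reactants: 12 (1α,2α,3β,4β)-2,4-bis(3,4-dimethoxyphenyl)cyclobutane-1,3-dicarboxylic acid
Product: 13 (1α,2α,3β,4β)-2,4-bis(3,4-dimethoxyphenyl)cyclobutane-1,3-dicarbonyl dichloride
Conditions: (COCl)2 (2.2 equiv), DMF (cat.), CH2Cl2, 0 → 23 °C
Reagents that add atoms: oxalyl chloride, O=C(Cl)C(Cl)=O
Why: Acid chloride formation through the chloroiminium (Vilsmeier-type) catalyst runs without base at or below room temperature, so the aryl methyl ethers and the four ring stereocentres should be untouched.

Step 5
Reactants: 10 5,6-dihydropyridin-2(1H)-one (two equivalents); 13 (1α,2α,3β,4β)-2,4-bis(3,4-dimethoxyphenyl)cyclobutane-1,3-dicarbonyl dichloride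
Product: 15 1,1'-{[(1α,2α,3β,4β)-2,4-bis(3,4-dimethoxyphenyl)cyclobutane-1,3-diyl]dicarbonyl}bis(5,6-dihydropyridin-2(1H)-one), via N-lithiated lactam 14 (not isolated)
Conditions: 10 (2.1 equiv), LiN(SiMe3)2 (2.1 equiv), THF, −78 °C; then 13 (1 equiv), −78 → 0 °C
Reagents that add atoms: 5,6-dihydropyridin-2(1H)-one (second equivalent of 10), O=C1C=CCCN1
Why: N-acylation of two equivalents of the lithium lactamate by the two acid chloride groups (imide formation) at low temperature should outrun ketene formation, so the stereocentres α to the carbonyl groups are carried through unchanged.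

Compound list
1 | 2-bromoethylamine hydrobromide | NCCBr.Br | starting material
2 | 1-(2-bromoethyl)-2,2,5,5-tetramethyl-1-aza-2,5-disilacyclopentane | C[Si]1(C)CC[Si](C)(C)N1CCBr | intermediate
3 | acetylene | C#C | starting material
4 | methyl chloroformate | COC(=O)Cl | starting material
5 | 2-(2,2,5,5-tetramethyl-1-aza-2,5-disilacyclopent-1-yl)ethyllithium | C[Si]1(C)CC[Si](C)(C)N1CC[Li] | intermediate
6 | lithium bis[2-(2,2,5,5-tetramethyl-1-aza-2,5-disilacyclopent-1-yl)ethyl]cuprate | [Li+].C[Si]1(C)CC[Si](C)(C)N1CC[Cu-]CCN1[Si](C)(C)CC[Si]1(C)C | intermediate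
7 | lithium bis[(Z)-4-(2,2,5,5-tetramethyl-1-aza-2,5-disilacyclopent-1-yl)but-1-en-1-yl]cuprate | [Li+].C[Si]1(C)CC[Si](C)(C)N1CC/C=C\[Cu-]/C=C\CCN1[Si](C)(C)CC[Si]1(C)C | intermediate
8 | methyl (Z)-5-(2,2,5,5-tetramethyl-1-aza-2,5-disilacyclopent-1-yl)pent-2-enoate | COC(=O)/C=C\CCN1[Si](C)(C)CC[Si]1(C)C | intermediate
9 | methyl (Z)-5-aminopent-2-enoate | COC(=O)/C=C\CCN | intermediate
10 | 5,6-dihydropyridin-2(1H)-one | O=C1C=CCCN1 | intermediate
11 | (E)-3,4-dimethoxycinnamic acid | COc1ccc(/C=C/C(=O)O)cc1OC | starting material
12 | (1α,2α,3β,4β)-2,4-bis(3,4-dimethoxyphenyl)cyclobutane-1,3-dicarboxylic acid (α-truxillic type: carboxyls trans to each other, aryls trans to each other, centrosymmetric) | COc1ccc([C@H]2[C@H](C(=O)O)[C@H](c3ccc(OC)c(OC)c3)[C@H]2C(=O)O)cc1OC | intermediate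
13 | (1α,2α,3β,4β)-2,4-bis(3,4-dimethoxyphenyl)cyclobutane-1,3-dicarbonyl dichloride | COc1ccc([C@H]2[C@H](C(=O)Cl)[C@H](c3ccc(OC)c(OC)c3)[C@H]2C(=O)Cl)cc1OC | intermediate
14 | lithium 2-oxo-5,6-dihydro-2H-pyridin-1-ide | [Li+].O=C1C=CCC[N-]1 | intermediate
15 | 1,1'-{[(1α,2α,3β,4β)-2,4-bis(3,4-dimethoxyphenyl)cyclobutane-1,3-diyl]dicarbonyl}bis(5,6-dihydropyridin-2(1H)-one), CNP0199212.1 | COc1ccc([C@H]2[C@H](C(=O)N3CCC=CC3=O)[C@H](c3ccc(OC)c(OC)c3)[C@H]2C(=O)N2CCC=CC2=O)cc1OC | target

Total step count: 5. Longest linear sequence: 3 steps (steps 1, 2 and 5, or steps 3, 4 and 5).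

Steps most likely to fail

Step 2. The β-amino alkyllithium or its cuprate may lose lithium disilylamide by β-elimination, the bromine–lithium exchange may be diverted into coupling, or acetylene may insert twice. The fallback sets out from 2 and comes back at 8. Acetylene 3 is monolithiated (n-BuLi, THF, −78 °C) to lithium acetylide F1, which is alkylated by 2 (DMPU, −78 → 23 °C) to give 1-(but-3-yn-1-yl)-2,2,5,5-tetramethyl-1-aza-2,5-disilacyclopentane F2. Deprotonation and acylation (n-BuLi, THF, −78 °C; then methyl chloroformate 4) should give methyl 5-(2,2,5,5-tetramethyl-1-aza-2,5-disilacyclopent-1-yl)pent-2-ynoate F3. Cis-semihydrogenation over the Lindlar catalyst (Pd/CaCO3 poisoned by Pb(OAc)2, quinoline, H2, EtOAc) should give 8, which the acid and base treatment of step 2 carries through 9 to 10. This replaces the carbocupration by classical acetylide chemistry and needs no β-amino organometallic.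

Step 3. The crystal may pack so that neighbouring double bonds are not antiparallel within bonding distance, which would leave the solid photostable or give only E/Z isomerisation at the surface. The fallback sets out from 11 and comes back at 12. Fischer esterification (MeOH, H2SO4, reflux) gives methyl (E)-3,4-dimethoxycinnamate F4. Irradiation of F4 in solution in the presence of BF3·OEt2 (CH2Cl2, Pyrex filter), where the excited Lewis acid complex of one ester molecule should add head-to-tail to a second, ground-state ester molecule, should give dimethyl (1α,2α,3β,4β)-2,4-bis(3,4-dimethoxyphenyl)cyclobutane-1,3-dicarboxylate F5. Non-epimerising cleavage of both ester groups (Me3SnOH, 1,2-dichloroethane, 80 °C; then aqueous KHSO4) returns 12.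

Step 5. The acid chloride may form a ketene under basic conditions and so epimerise the cyclobutane carbons, or the ambident lactamate may be acylated on oxygen or add in conjugate fashion. The fallback sets out from 10 and comes back at 15. N-Silylation of 10 (Me3SiCl, Et3N, CH2Cl2, 0 °C) gives 1-(trimethylsilyl)-5,6-dihydropyridin-2(1H)-one F6. Heating two equivalents of F6 with 13 (toluene, 80 °C) should transfer both acyl groups to nitrogen with loss of chlorotrimethylsilane under base-free conditions and give 15.

Further compounds
F1 | step 2 | lithium acetylide | [Li]C#C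
F2 | step 2 | 1-(but-3-yn-1-yl)-2,2,5,5-tetramethyl-1-aza-2,5-disilacyclopentane | C#CCCN1[Si](C)(C)CC[Si]1(C)C
F3 | step 2 | methyl 5-(2,2,5,5-tetramethyl-1-aza-2,5-disilacyclopent-1-yl)pent-2-ynoate | COC(=O)C#CCCN1[Si](C)(C)CC[Si]1(C)C
F4 | step 3 | methyl (E)-3,4-dimethoxycinnamate | COC(=O)/C=C/c1ccc(OC)c(OC)c1
F5 | step 3 | dimethyl (1α,2α,3β,4β)-2,4-bis(3,4-dimethoxyphenyl)cyclobutane-1,3-dicarboxylate | COc1ccc([C@H]2[C@H](C(=O)OC)[C@H](c3ccc(OC)c(OC)c3)[C@H]2C(=O)OC)cc1OC
F6 | step 5 | 1-(trimethylsilyl)-5,6-dihydropyridin-2(1H)-one | C[Si](C)(C)N1CCC=CC1=O
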